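Assumption: compounds 1, 3, 9 and 12, both antipodes of the phosphoramidite ligand and of the prolinol catalyst, and all common reagents are taken as commercial. Core atoms are cited in naphthalen-2(4aH)-one numbering (C2 carbonyl, C3 enol oxygen, C4a quaternary methyl, C5 secondary methyl, C6 ester oxygen).

**Retrosynthetic overview**
1. Target 18 ⇐ bis-silyl ester 17 by one global desilylation.
2. 17 ⇐ trienone 8 + dienoic acid 14: the C6–O ester bond is made by an oxidative ε-acyloxylation that joins the fragments and sets C6.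
3. 8 ⇐ diosphenol 6 (bis-silylation, then DDQ dehydrogenation) ⇐ octalone 5 (autoxidation).
4. 5 ⇐ (3S)-2,3-dimethylcyclohexanone 2 + methyl vinyl ketone 3. Ring A is bought as enone 1 and receives its methyl by asymmetric conjugate addition; ring B is then closed by Robinson annulation. No other ring is formed.
5. 14 ⇐ silyloxy aldehyde 11 + phosphonate 12 (vinylogous Horner–Wadsworth–Emmons); 11 ⇐ butanal 9 (organocatalytic hydroxymethylation).

**Route**

Step 1
Reactants: 1 2-methylcyclohex-2-en-1-one
Product: 2 (3S)-2,3-dimethylcyclohexan-1-one (mixture of C2 epimers)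
Conditions: AlMe3 (1.4 equiv), CuTC [Cu(O2CC4H3S)] (2 mol%), O,O′-(1,1′-binaphthalene-2,2′-diyl) N,N-bis(1-phenylethyl)phosphoramidite (4 mol%, antipode that gives 3S), Et2O, −30 °C; 1 M HCl
Reagents that add atoms: trimethylaluminium, C[Al](C)C
Why: Copper-catalysed asymmetric conjugate addition of a methylaluminium reagent to an α-substituted cyclic enone; the chiral phosphoramidite–copper complex delivers methyl to one enone face and fixes C3 (expected ≥90% ee), while C2 is left as an epimer mixture because it is re-enolised in step 2.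

Step 2
Reactants: 2 (3S)-2,3-dimethylcyclohexan-1-one; 3 methyl vinyl ketone
Product: 5 (4aR,5S)-4a,5-dimethyl-4,4a,5,6,7,8-hexahydronaphthalen-2(3H)-one, via Michael adduct diketone 4 (not isolated)
Conditions: conc. H2SO4 (cat.), toluene, 0 °C → reflux (Dean–Stark)
Reagents that add atoms: none
Why: Acid-catalysed Robinson annulation (Michael addition of the more substituted enol, then aldol condensation) closes ring B; the enone adds to the enol face anti to the neighbouring C3 methyl, so the new quaternary methyl ends cis to the secondary methyl (expected about 6–9:1, minor trans isomer removed by chromatography).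

Step 3
Reactants: 5 (4aR,5S)-4a,5-dimethyl-4,4a,5,6,7,8-hexahydronaphthalen-2(3H)-one
Product: 6 (4aS,5S)-3-hydroxy-4a,5-dimethyl-5,6,7,8-tetrahydronaphthalen-2(4aH)-one
Conditions: O2 (1 atm), KOtBu (3 equiv), tBuOH/THF, 0 °C → rt; 1 M HCl
Reagents that add atoms: dioxygen, O=O
Why: Base-mediated autoxidation in which the α′-enolate traps O2 and the α-hydroperoxide loses water (Kornblum–DeLaMare type) to the 2,3-dione, which rests as the conjugated diosphenol, as when enone steroids give 2-hydroxy-1,4-dien-3-ones; no stereocentre is touched.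

Step 4
Reactants: 6 (4aS,5S)-3-hydroxy-4a,5-dimethyl-5,6,7,8-tetrahydronaphthalen-2(4aH)-one
Product: 7 (4aS,5S)-2,3-bis[(tert-butyldimethylsilyl)oxy]-4a,5-dimethyl-4a,5,6,7-tetrahydronaphthalene
Conditions: TBSOTf (2.4 equiv), Et3N (3.5 equiv), CH2Cl2, 0 °C → rt
Reagents that add atoms: tert-butyldimethylsilyl trifluoromethanesulfonate, CC(C)(C)[Si](C)(C)OS(=O)(=O)C(F)(F)F
Why: Silylation of the acidic enol OH followed by soft (silyl triflate/amine) vinylogous enolisation; with C3 fully substituted the only removable proton is on the γ-CH2 (C8), so a single extended bis(silyloxy)triene forms.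

Step 5
Reactants: 7 (4aS,5S)-2,3-bis[(tert-butyldimethylsilyl)oxy]-4a,5-dimethyl-4a,5,6,7-tetrahydronaphthalene
Product: 8 (4aS,5S)-3-[(tert-butyldimethylsilyl)oxy]-4a,5-dimethyl-5,6-dihydronaphthalen-2(4aH)-one
Conditions: DDQ (1.05 equiv), 2,4,6-collidine (1.5 equiv), CH2Cl2, 0 °C
Reagents that add atoms: none
Why: DDQ dehydrogenation of a silyl dienol ether (hydride abstraction from the δ-carbon C7, then loss of the O2 silyl group) gives the linearly conjugated trienone, the transform that turns steroidal 3,5-dienol ethers into 4,6-dien-3-ones; the hindered, carbonyl-conjugated C3 silyl enol ether is retained.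

Step 6
Reactants: 9 butanal
Product: 11 (S)-2-{[(tert-butyldimethylsilyl)oxy]methyl}butanal, via hydroxy aldehyde 10 (not isolated)
Conditions: aq. CH2O (37%), (R)-α,α-diphenylprolinol trimethylsilyl ether (10 mol%), pH 7 phosphate buffer, toluene, rt; organic layer separated and dried, then TBSCl, imidazole, 0 °C
Reagents that add atoms: formaldehyde, C=O; tert-butyldimethylsilyl chloride, CC(C)(C)[Si](C)(C)Cl
Why: Organocatalytic enamine cross-aldol (α-hydroxymethylation) in which formaldehyde enters the enamine face opposite the diphenyl(silyloxy)methyl group and sets the 2S centre (expected about 90–95% ee); immediate silylation stops dimerisation and dehydration of the β-hydroxy aldehyde.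

Step 7
Reactants: 11 (S)-2-{[(tert-butyldimethylsilyl)oxy]methyl}butanal; 12 triethyl (E)-4-phosphonobut-2-enoate
Product: 13 ethyl (2E,4E,6R)-6-{[(tert-butyldimethylsilyl)oxy]methyl}octa-2,4-dienoate
Conditions: LiN(SiMe3)2, THF, −78 °C; then 11, −78 → 0 °C
Reagents that add atoms: none
Why: Vinylogous Horner–Wadsworth–Emmons olefination gives the (2E,4E)-dienoate (typically ≥10:1), and the stabilised lithiated phosphonate is too weak a base at −78 °C to epimerise the α-stereocentre.

Step 8
Reactants: 13 ethyl (2E,4E,6R)-6-{[(tert-butyldimethylsilyl)oxy]methyl}octa-2,4-dienoate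
Product: 14 (2E,4E,6R)-6-{[(tert-butyldimethylsilyl)oxy]methyl}octa-2,4-dienoic acid
Conditions: LiOH·H2O, THF/MeOH/H2O, rt; 1 M HCl to pH 4, 0 °C
Reagents that add atoms: lithium hydroxide, [Li+].[OH-]
Why: Ester saponification; the primary silyl ether and the diene geometry are stable to aqueous LiOH at room temperature.

Step 9
Reactants: 8 (4aS,5S)-3-[(tert-butyldimethylsilyl)oxy]-4a,5-dimethyl-5,6-dihydronaphthalen-2(4aH)-one; 14 (2E,4E,6R)-6-{[(tert-butyldimethylsilyl)oxy]methyl}octa-2,4-dienoic acid
Product: 17 (4aS,5R,6S)-3-[(tert-butyldimethylsilyl)oxy]-4a,5-dimethyl-2-oxo-2,4a,5,6-tetrahydronaphthalen-6-yl (2E,4E,6R)-6-{[(tert-butyldimethylsilyl)oxy]methyl}octa-2,4-dienoate, via silyl trienol ether 15 (not isolated), via bis(acyloxy)iodane 16 (not isolated)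
Conditions: flask 1: 8, TMSOTf (1.2 equiv), Et3N (1.15 equiv), CH2Cl2, −20 → 0 °C; flask 2: 14 (2.2 equiv, half recovered), PhIO (1.1 equiv), 4 Å MS, CH2Cl2, rt; flask 1 added to flask 2 with BF3·OEt2 (1.5 equiv), −78 → −40 °C; Et3N, then aq. NaHCO3
Reagents that add atoms: none
Why: Proposed new method: a doubly vinylogous (ε-selective) umpolung acyloxylation in which silyl trienol ether 15 attacks the BF3-activated bis(acyloxy)iodobenzene 16 to give a trienol-bound trivalent iodine species whose electrophilic terminus C6 is captured by the carboxylate ligand with loss of iodobenzene; C6 is expected because it is the unhindered terminus and the only site that restores the fully conjugated dienone (a C8 adduct can transpose suprafacially to C6), and the C–O bond should form along the axial trajectory anti to the pseudoaxial C5–H, that is on the face of the angular methyl, giving the 5,6-cis (6S) ester as in the 6β-functionalisation of steroidal dienol ethers; the closest known reaction type is the α-acyloxylation of ketone silyl enol ethers with PhI(O2CR)2/BF3 and the vinylogous γ-oxidation of silyl dienol ethers.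

Step 10
Reactants: 17 (4aS,5R,6S)-3-[(tert-butyldimethylsilyl)oxy]-4a,5-dimethyl-2-oxo-2,4a,5,6-tetrahydronaphthalen-6-yl (2E,4E,6R)-6-{[(tert-butyldimethylsilyl)oxy]methyl}octa-2,4-dienoate
Product: 18 septeremophilane E, (4aS,5R,6S)-3-hydroxy-4a,5-dimethyl-2-oxo-2,4a,5,6-tetrahydronaphthalen-6-yl (2E,4E,6R)-6-(hydroxymethyl)octa-2,4-dienoate
Conditions: HF·pyridine, pyridine, THF, 0 °C → rt
Reagents that add atoms: none
Why: Buffered fluoride desilylation removes the silyl enol ether and the primary silyl ether in one operation without touching the allylic dienoate or the dienone, releasing the diosphenol and the primary alcohol.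

**Compound list**
1 | 2-methylcyclohex-2-en-1-one | CC1=CCCCC1=O | starting material
2 | (3S)-2,3-dimethylcyclohexan-1-one (C2 epimer mixture) | C[C@H]1CCCC(=O)C1C | intermediate
3 | methyl vinyl ketone (but-3-en-2-one) | CC(=O)C=C | starting material
4 | (2R,3S)-2,3-dimethyl-2-(3-oxobutyl)cyclohexan-1-one | CC(=O)CC[C@@]1(C)C(=O)CCC[C@@H]1C | intermediate (not isolated)
5 | (4aR,5S)-4a,5-dimethyl-4,4a,5,6,7,8-hexahydronaphthalen-2(3H)-one | C[C@H]1CCCC2=CC(=O)CC[C@]12C | intermediate
6 | (4aS,5S)-3-hydroxy-4a,5-dimethyl-5,6,7,8-tetrahydronaphthalen-2(4aH)-one | C[C@H]1CCCC2=CC(=O)C(O)=C[C@]12C | intermediate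
7 | (4aS,5S)-2,3-bis[(tert-butyldimethylsilyl)oxy]-4a,5-dimethyl-4a,5,6,7-tetrahydronaphthalene | C[C@H]1CCC=C2C=C(O[Si](C)(C)C(C)(C)C)C(O[Si](C)(C)C(C)(C)C)=C[C@]12C | intermediate
8 | (4aS,5S)-3-[(tert-butyldimethylsilyl)oxy]-4a,5-dimethyl-5,6-dihydronaphthalen-2(4aH)-one | C[C@H]1CC=CC2=CC(=O)C(O[Si](C)(C)C(C)(C)C)=C[C@]12C | intermediate
9 | butanal | CCCC=O | starting material
10 | (S)-2-(hydroxymethyl)butanal | CC[C@H](C=O)CO | intermediate (not isolated)
11 | (S)-2-{[(tert-butyldimethylsilyl)oxy]methyl}butanal | CC[C@H](C=O)CO[Si](C)(C)C(C)(C)C | intermediate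
12 | triethyl (E)-4-phosphonobut-2-enoate (triethyl 4-phosphonocrotonate) | CCOC(=O)/C=C/CP(=O)(OCC)OCC | starting material
13 | ethyl (2E,4E,6R)-6-{[(tert-butyldimethylsilyl)oxy]methyl}octa-2,4-dienoate | CC[C@H](/C=C/C=C/C(=O)OCC)CO[Si](C)(C)C(C)(C)C | intermediate
14 | (2E,4E,6R)-6-{[(tert-butyldimethylsilyl)oxy]methyl}octa-2,4-dienoic acid | CC[C@H](/C=C/C=C/C(=O)O)CO[Si](C)(C)C(C)(C)C | intermediate
15 | (4aS,5S)-3-[(tert-butyldimethylsilyl)oxy]-4a,5-dimethyl-2-[(trimethylsilyl)oxy]-4a,5-dihydronaphthalene | C[C@H]1C=CC=C2C=C(O[Si](C)(C)C)C(O[Si](C)(C)C(C)(C)C)=C[C@]12C | intermediate (not isolated)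
16 | {bis[(2E,4E,6R)-6-{[(tert-butyldimethylsilyl)oxy]methyl}octa-2,4-dienoyloxy]iodo}benzene | CC[C@H](/C=C/C=C/C(=O)OI(OC(=O)/C=C/C=C/[C@@H](CC)CO[Si](C)(C)C(C)(C)C)c1ccccc1)CO[Si](C)(C)C(C)(C)C | intermediate (not isolated)
17 | (4aS,5R,6S)-3-[(tert-butyldimethylsilyl)oxy]-4a,5-dimethyl-2-oxo-2,4a,5,6-tetrahydronaphthalen-6-yl (2E,4E,6R)-6-{[(tert-butyldimethylsilyl)oxy]methyl}octa-2,4-dienoate | CC[C@H](/C=C/C=C/C(=O)O[C@H]1C=CC2=CC(=O)C(O[Si](C)(C)C(C)(C)C)=C[C@]2(C)[C@H]1C)CO[Si](C)(C)C(C)(C)C | intermediate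
18 | septeremophilane E | CC[C@H](/C=C/C=C/C(=O)O[C@H]1C=CC2=CC(=O)C(O)=C[C@]2(C)[C@H]1C)CO | target

**Step count**
Total: 10 steps. Longest linear sequence: 7 steps (steps 1–5, 9, 10).

**Three steps most likely to fail**

Step 9, the new acyloxylation. The risks are:
- loss of the C5 proton from the cationic intermediate, giving the fully unsaturated 4aH-naphthalenone;
- capture at C8 or C1 instead of C6;
- the 6R epimer, if the carboxylate enters anti to the angular methyl;
- attack of the iodane on the C3 silyl enol ether.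

The fallback uses only known reactions, sets out from 8 and comes back at 17. Allylic oxidation of the ε-CH2 of 8 under the enone-to-enedione conditions (Pd(OH)2 on carbon, tBuOOH, K2CO3, CH2Cl2) gives (4aR,5R)-3-[(tert-butyldimethylsilyl)oxy]-4a,5-dimethyl-4a,5-dihydronaphthalene-2,6-dione F1. Luche reduction (NaBH4, CeCl3·7H2O, MeOH, −78 °C) is expected to select the more electrophilic, less hindered C6 carbonyl, with hydride entering anti to the axial angular methyl as in the reduction of 2-, 4- and 6-oxo steroids to axial alcohols. This gives (4aS,5R,6S)-3-[(tert-butyldimethylsilyl)oxy]-6-hydroxy-4a,5-dimethyl-5,6-dihydronaphthalen-2(4aH)-one F2. Acid 14 is then activated with 2,4,6-trichlorobenzoyl chloride and Et3N as (2E,4E,6R)-6-{[(tert-butyldimethylsilyl)oxy]methyl}octa-2,4-dienoic 2,4,6-trichlorobenzoic anhydride F3, and F2 with DMAP in toluene gives 17 with retention at C6.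

Step 3, the autoxidation. Oxygen may be taken up at the γ-carbon (C8) instead of C3, or the diosphenol may be over-oxidised to ring-cleaved acids. The fallback sets out from 5 and comes back at 6. The kinetic α′-enolate (LiN(SiMe3)2, THF, −78 °C) is hydroxylated with 2-(phenylsulfonyl)-3-phenyloxaziridine to give (4aR,5S)-3-hydroxy-4a,5-dimethyl-4,4a,5,6,7,8-hexahydronaphthalen-2(3H)-one F4 as a C3 epimer mixture. Swern oxidation [(COCl)2, DMSO, Et3N] then gives the 2,3-dione, which tautomerises to 6.

Step 6, hydroxymethylation and silylation. The β-hydroxy aldehyde 10 is water-soluble, dimerises and dehydrates readily, so silylation of the crude material may give a poor yield or erode the enantiomeric excess. The fallback sets out from 10 and comes back at 13, bypassing 11 and step 7. Aldehyde 10 is trapped in the same flask by Wittig olefination with the water-tolerant stabilised ylide ethyl (2E)-4-(triphenyl-λ5-phosphanylidene)but-2-enoate, and the 4Z portion is equilibrated with catalytic I2 to give ethyl (2E,4E,6R)-6-(hydroxymethyl)octa-2,4-dienoate F5. This stable alcohol is silylated (TBSCl, imidazole) to 13.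

Further compounds
F1 | step 9 | (4aR,5R)-3-[(tert-butyldimethylsilyl)oxy]-4a,5-dimethyl-4a,5-dihydronaphthalene-2,6-dione | C[C@H]1C(=O)C=CC2=CC(=O)C(O[Si](C)(C)C(C)(C)C)=C[C@]12C
F2 | step 9 | (4aS,5R,6S)-3-[(tert-butyldimethylsilyl)oxy]-6-hydroxy-4a,5-dimethyl-5,6-dihydronaphthalen-2(4aH)-one | C[C@H]1[C@@H](O)C=CC2=CC(=O)C(O[Si](C)(C)C(C)(C)C)=C[C@]12C
F3 | step 9 | (2E,4E,6R)-6-{[(tert-butyldimethylsilyl)oxy]methyl}octa-2,4-dienoic 2,4,6-trichlorobenzoic anhydride | CC[C@H](/C=C/C=C/C(=O)OC(=O)c1c(Cl)cc(Cl)cc1Cl)CO[Si](C)(C)C(C)(C)C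
F4 | step 3 | (4aR,5S)-3-hydroxy-4a,5-dimethyl-4,4a,5,6,7,8-hexahydronaphthalen-2(3H)-one (C3 epimer mixture) | C[C@H]1CCCC2=CC(=O)C(O)C[C@]12C
F5 | step 6 | ethyl (2E,4E,6R)-6-(hydroxymethyl)octa-2,4-dienoate | CC[C@H](/C=C/C=C/C(=O)OCC)CO
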